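Decide first what stopped red: read it as lost carrier, not as a shortage of salt.

in all of them: salt in the second phase 14.3 mM; spent carrier 0.78 mM
- blue: starting material 0.81 mM; run made earlier
- red: starting material 15 mM; run made earlier
- midnight: starting material 1.5 mM; time 6.0 d; volume of the second phase over the first 1.0
- autumn: starting material 3.0 mM; time 6.0 d; volume of the second phase over the first 1.0
- dawn: starting material 6.0 mM; time 6.0 d; volume of the second phase over the first 1.0
- summer: starting material 12 mM; time 6.0 d; volume of the second phase over the first 1.0
- noon: starting material 20 mM; time 6.0 d; volume of the second phase over the first 1.0

| run | time / d | product / % |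
|---|---|---|
| blue | 0.250 | 78.1 |
| blue | 0.417 | 90.8 |
| blue | 0.833 | 99.6 |
| blue | 1.67 | 97.7 |
| blue | 3.00 | 97.7 |
| red | 0.250 | 24.4 |
| red | 0.833 | 38.3 |
| red | 1.25 | 41.9 |
| red | 2.00 | 43.4 |
| red | 3.00 | 43.5 |

(scatter of a reading: 1 percentage point)

- charges count per volume of the first phase; a concentration in a rate is the amount of a species over the volume of its own phase; every rate counts per litre of the first phase
- what was read earlier has a scatter of 1 percentage point, one standard deviation
- the earlier runs hold the two phases in the same ratio of volumes as the flask asked about
- "hardly changes" means that all values lie within two and a half points (for a concentration: within two and a half percent of the largest)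

- [product] at the end for midnight, autumn, dawn, summer, noon, in this order
- the course of these numbers from the first flask to the last (rises, then falls / falls, then rises / hardly changes / rises all the way / falls all the way)

Climb the ladder of times from the fastest rung. In 0.250 d red made product amounting to 4.69 times the carrier charged, so one round of the carrier takes about 0.0533 d on average over that time. That is far shorter than the next rung, the 2.00 d at which red stands at 43.4%, against 43.5% at 3.00 d. So red's carrier stops after a limited number of rounds, at 6.52 mM of product, although more salt was charged. The top rung is the asked 6.0 d, longer than red's stop, so read each flask as its end state.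

Assume that starting material attacks spent carrier while salt recharges it. Then carrier lost per product grows with c(starting material)/c(salt). The loss number, carrier lost per product divided by that ratio of means between charge and stop, is 0.116 in red, counting one salt and one starting material per product.

Now iterate: guess the product, take the means, find the product at which the loss equals the carrier charged (or, with carrier to spare, subtract the loss from the charge), and put it back in.

| flask | first round | second round |
|---|---|---|
| midnight | 1.5 mM | 1.49 mM |
| autumn | 3.0 mM | 2.96 mM |
| dawn | 6.0 mM | 5.81 mM |
| summer | 8.87 mM | 9.22 mM |
| noon | 4.53 mM | 4.65 mM |

By my reckoning dawn loses 0.185 mM of carrier, less than its charge, so in dawn my limiting reagent is starting material. My row therefore rises, then falls.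

The forecast, holding that “No run shows excess starting material lowering the yield”, gave 1.48 mM, 2.95 mM, 5.6 mM, 6.4 mM, 6.6 mM, rises all the way, which parts from my row at summer and noon.

The flask gives 1.48 mM, 2.93 mM, 5.75 mM, 7.97 mM, 4.94 mM: rises, then falls.

    spent carrier + salt in the second phase ⇌ fresh carrier + spent salt in the second phase (K = 0.490, k = 120 L mol⁻¹ h⁻¹)
    starting material + fresh carrier → product + spent carrier (k = 470 L mol⁻¹ h⁻¹)
    starting material + spent carrier → spent catalyst (k = 12.0 L mol⁻¹ h⁻¹)

At the start of midnight, the forward rate at which spent carrier passes to fresh carrier is 95 times the rate at which it passes to spent catalyst, and midnight ends with spent catalyst at 2.73% of the catalyst charged. Noon ends with spent catalyst at 100% and 71% of its starting material left, summer with 99.7% and 27%. From these end states the loss number reads 0.109 in noon and 0.132 in summer.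

All runs stem from a simulated flask with made-up constants; the scatter is artificial.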